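The route rests on cutting the aryl ether bond O1–C7a of the dihydrobenzofuran (benzofuran numbering, ring A = benzo ring). O1 sits on the secondary benzylic carbon C2. Oxygen-bearing C2 and carboxyl-bearing C3 stand in the β-hydroxy carbonyl relationship of an aldol, so an auxiliary-controlled syn-aldol can set both centres in an open chain. A copper-catalysed intramolecular O-arylation then links the C2 alkoxide to the ortho C–Br carbon of ring A. This closes the five-membered ring in one operation without touching C2 or C3, and syn becomes trans. The precursor is a syn-1,2-diarylpropane-1,3-diol carrying the ring A bromide, its primary oxygen blocked as a trityl ether that cannot migrate. Carboxylate-directed C4–H olefination and debenzylation complete the target.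

Key step: step 8

Remark: core atoms are numbered as in benzofuran (O1, C2, C3, C3a, C4–C7, C7a). Enol ether 3 is carried as an E/Z mixture because both isomers converge on 4.

Step 1
Reactants: 1 2-bromo-3-hydroxybenzaldehyde
Product: 2 3-(benzyloxy)-2-bromobenzaldehyde
Conditions: BnBr (1.1 equiv), K2CO3 (1.5 equiv), DMF, rt
Reagents that add atoms: benzyl bromide, BrCc1ccccc1
Why: Williamson ether synthesis, in which the phenoxide made by K2CO3 displaces bromide from benzyl bromide (SN2); benzyl is chosen because it withstands every later base, hydride, copper and palladium step.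

Step 2
Reactants: 2 3-(benzyloxy)-2-bromobenzaldehyde
Product: 3 1-(benzyloxy)-2-bromo-3-(2-methoxyethenyl)benzene (E/Z mixture)
Conditions: Ph3P(CH2OMe)Cl (1.4 equiv), KOtBu (1.35 equiv), THF, 0 °C to rt
Reagents that add atoms: (methoxymethyl)triphenylphosphonium chloride, COC[P+](c1ccccc1)(c1ccccc1)c1ccccc1.[Cl-]
Why: Wittig olefination of a non-enolisable aldehyde with the methoxymethylidene ylide adds the one missing carbon, and the alkene geometry does not matter because it is lost on hydrolysis.

Step 3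
Reactants: 3 1-(benzyloxy)-2-bromo-3-(2-methoxyethenyl)benzene
Product: 5 2-[3-(benzyloxy)-2-bromophenyl]acetic acid, via arylacetaldehyde 4 (not isolated)
Conditions: 2 M aq HCl, THF, 50 °C; extractive work-up, then crude 4, NaClO2, NaH2PO4, 2-methyl-2-butene, t-BuOH–H2O, rt
Reagents that add atoms: water, O; sodium chlorite, [Na+].[O-]Cl=O
Why: Acid hydrolysis of the enol ether followed by Pinnick oxidation of the unpurified, self-condensation-prone aldehyde should give the acid, with 2-methyl-2-butene trapping HOCl before it can chlorinate the alkoxyarene.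

Step 4
Reactants: 5 2-[3-(benzyloxy)-2-bromophenyl]acetic acid; 6 (S)-4-benzyl-1,3-oxazolidin-2-one
Product: 8 (S)-4-benzyl-3-{2-[3-(benzyloxy)-2-bromophenyl]acetyl}-1,3-oxazolidin-2-one, via mixed pivalic anhydride 7 (not isolated)
Conditions: PivCl (1.1 equiv), Et3N (2.5 equiv), THF, −20 °C; then LiCl (1.1 equiv), 6, −20 °C to rt
Reagents that add atoms: none
Why: N-acylation of the oxazolidinone through the mixed anhydride (LiCl/Et3N variant) attacks the less hindered arylacetyl carbonyl and needs no organolithium base that could exchange with the C–Br bond.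

Step 5
Reactants: 8 (S)-4-benzyl-3-{2-[3-(benzyloxy)-2-bromophenyl]acetyl}-1,3-oxazolidin-2-one; 9 3,4-bis(benzyloxy)benzaldehyde
Product: 12 (S)-4-benzyl-3-{(2S,3S)-2-[3-(benzyloxy)-2-bromophenyl]-3-[3,4-bis(benzyloxy)phenyl]-3-hydroxypropanoyl}-1,3-oxazolidin-2-one (syn), via boron enolate 10 (not isolated), via boron aldolate 11 (not isolated)
Conditions: Bu2BOTf (1.2 equiv), iPr2NEt (1.4 equiv), CH2Cl2, −78 to 0 °C; 9 (1.1 equiv), −78 to 0 °C; then pH 7 buffer, MeOH, 30% H2O2, 0 °C
Reagents that add atoms: none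
Why: Evans syn-aldol reaction, in which the Z-boron enolate reacts through a Zimmerman–Traxler chair on the enolate face turned away from the benzyl group of the dipole-opposed (S)-auxiliary, setting (2S,3S), the future C3 and C2, in one bond formation.

Step 6
Reactants: 12 syn-aldol imide
Product: 13 (1S,2R)-2-[3-(benzyloxy)-2-bromophenyl]-1-[3,4-bis(benzyloxy)phenyl]propane-1,3-diol
Conditions: LiBH4 (2.5 equiv), MeOH (2.5 equiv), THF, 0 °C
Reagents that add atoms: none
Why: Reductive cleavage of the N-acyl oxazolidinone by LiBH4 reduces only the exocyclic carbonyl to CH2OH and frees the auxiliary; no bond at either stereocentre breaks (the C2 descriptor changes by priority only) and the cold, weakly basic medium holds back retro-aldol cleavage.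

Step 7
Reactants: 13 (1S,2R)-diol
Product: 14 (1S,2R)-2-[3-(benzyloxy)-2-bromophenyl]-1-[3,4-bis(benzyloxy)phenyl]-3-(trityloxy)propan-1-ol
Conditions: TrCl (1.3 equiv), Et3N (2 equiv), DMAP (0.1 equiv), CH2Cl2, rt
Reagents that add atoms: trityl chloride, ClC(c1ccccc1)(c1ccccc1)c1ccccc1
Why: Tritylation (SN1-type transfer of the trityl cation) takes the primary hydroxyl for steric reasons and leaves the hindered benzylic one free, and a carbon-based ether is preferred to a silyl ether because it cannot move to a neighbouring alkoxide.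

Step 8
Reactants: 14 (1S,2R)-2-[3-(benzyloxy)-2-bromophenyl]-1-[3,4-bis(benzyloxy)phenyl]-3-(trityloxy)propan-1-ol
Product: 15 (2S,3R)-7-(benzyloxy)-2-[3,4-bis(benzyloxy)phenyl]-3-[(trityloxy)methyl]-2,3-dihydro-1-benzofuran (trans)
Conditions: CuI (15 mol %), 3,4,7,8-tetramethyl-1,10-phenanthroline (30 mol %), Cs2CO3 (2 equiv), toluene, 110 °C, argon
Reagents that add atoms: none
Why: Cs2CO3 deprotonates the secondary benzylic alcohol, the alkoxide binds the phenanthroline-ligated monovalent copper, the neighbouring C–Br bond adds oxidatively to give an aryl(alkoxo) complex of trivalent copper, and C–O reductive elimination forms C7a–O1 and returns the catalyst. This is an intramolecular Ullmann-type etherification, the known copper-catalysed cyclisation of 2-(2-haloaryl)ethanols to 2,3-dihydrobenzofurans, run with the electron-rich tetramethylphenanthroline that suits secondary alcohols and aryl bromides. The ring O1–C2–C3–C3a–C7a closes as a five-membered ring by delivery of the tethered oxygen to the sp2 carbon C7a with bromide leaving outside the ring (5-exo type), through a six-membered cupracycle. No stereocentre is made: neither the C2–O bond nor any bond at C3 is broken, so the (1S,2R)-syn chain passes with retention into the (2S,3R)-trans ring. The selectivity needed is between the two oxygens, because the primary one could close an isomeric five-membered ring onto the same carbon; the trityl ether blocks it and, offering no silicon centre for the alkoxide to attack, stays where it is at 110 °C. With C3 at the alcohol oxidation level there is no acidic C3–H, so retro-aldol cleavage, epimerisation and β-elimination are shut off, and argon keeps copper from dehydrogenating the carbinol.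

Step 9
Reactants: 15 trans trityl ether
Product: 16 [(2S,3R)-7-(benzyloxy)-2-[3,4-bis(benzyloxy)phenyl]-2,3-dihydro-1-benzofuran-3-yl]methanol
Conditions: camphorsulfonic acid (0.1 equiv), MeOH–CH2Cl2 1:1, rt
Reagents that add atoms: none
Why: Acid-catalysed SN1 solvolysis of the trityl ether, in which the trityl cation ionises far faster than the ring C2–O1 bond or the benzyl ethers and is carried off by methanol.

Step 10
Reactants: 16 primary alcohol
Product: 18 (2S,3S)-7-(benzyloxy)-2-[3,4-bis(benzyloxy)phenyl]-2,3-dihydro-1-benzofuran-3-carboxylic acid, via C3 aldehyde 17 (not isolated)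
Conditions: TEMPO (0.2 equiv), PhI(OAc)2 (2.5 equiv), MeCN–CH2Cl2–H2O, rt
Reagents that add atoms: water, O
Why: Oxoammonium (TEMPO/PhI(OAc)2) oxidation takes the alcohol through the aldehyde hydrate to the acid in a near-neutral medium that avoids E1cB opening of the β-aryloxy aldehyde, and C3 already holds the more stable trans arrangement, so transient enolisation has nothing to erode.

Step 11
Reactants: 19 (R)-3-(3,4-dihydroxyphenyl)lactic acid (danshensu)
Product: 20 methyl (R)-3-(3,4-dihydroxyphenyl)-2-hydroxypropanoate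
Conditions: TsOH·H2O (0.1 equiv), MeOH, reflux, N2
Reagents that add atoms: methanol, CO
Why: Fischer esterification proceeds at the carboxyl carbon only, so the α-stereocentre is untouched, and the catechol is stable in acid under nitrogen.

Step 12
Reactants: 20 methyl (R)-3-(3,4-dihydroxyphenyl)-2-hydroxypropanoate
Product: 21 methyl (R)-3-[3,4-bis(benzyloxy)phenyl]-2-hydroxypropanoate
Conditions: BnBr (2.2 equiv), K2CO3 (2.5 equiv), acetone, reflux, N2
Reagents that add atoms: benzyl bromide, BrCc1ccccc1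
Why: Williamson ether synthesis that is chemoselective by acidity, since K2CO3 ionises the two phenols but neither the secondary alcohol nor the α-C–H.

Step 13
Reactants: 21 methyl (R)-3-[3,4-bis(benzyloxy)phenyl]-2-hydroxypropanoate
Product: 22 methyl (R)-2-(acryloyloxy)-3-[3,4-bis(benzyloxy)phenyl]propanoate
Conditions: acryloyl chloride (1.3 equiv), Et3N (1.6 equiv), CH2Cl2, 0 °C
Reagents that add atoms: acryloyl chloride, C=CC(=O)Cl
Why: O-acylation of the secondary alcohol by an acid chloride with an amine base forms the ester at oxygen, so the (R) centre is retained.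

Step 14
Reactants: 18 (2S,3S)-dihydrobenzofuran-3-carboxylic acid; 22 methyl (R)-2-(acryloyloxy)-3-[3,4-bis(benzyloxy)phenyl]propanoate
Product: 23 (2S,3S)-7-(benzyloxy)-2-[3,4-bis(benzyloxy)phenyl]-4-[(E)-3-{[(R)-1-[3,4-bis(benzyloxy)phenyl]-3-methoxy-3-oxopropan-2-yl]oxy}-3-oxoprop-1-enyl]-2,3-dihydro-1-benzofuran-3-carboxylic acid
Conditions: Pd(OAc)2 (10 mol %), N-acetyl-L-isoleucine (20 mol %), KHCO3 (2 equiv), 22 (1.2 equiv), O2 (1 atm), t-AmylOH, 85 °C; then 1 M HCl work-up
Reagents that add atoms: none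
Why: Carboxylate-directed C–H olefination (oxidative Heck, Fujiwara–Moritani type) as known for phenylacetic acids: the C3 carboxylate steers divalent palladium to C4–H through a six-membered palladacycle, the only ortho site since C7a is substituted; syn-insertion of the acrylate and β-hydride elimination give the E-cinnamate, and O2 reoxidises zerovalent palladium.

Step 15
Reactants: 23 pentabenzyl ether
Product: 24 (2S,3S)-2-(3,4-dihydroxyphenyl)-4-[(E)-3-{[(R)-1-(3,4-dihydroxyphenyl)-3-methoxy-3-oxopropan-2-yl]oxy}-3-oxoprop-1-enyl]-7-hydroxy-2,3-dihydro-1-benzofuran-3-carboxylic acid (CNP0120702.1)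
Conditions: BCl3 (1 M in CH2Cl2, 12 equiv), pentamethylbenzene (15 equiv), CH2Cl2, −78 °C; quench THF–H2O at −78 °C; argon, reversed-phase purification
Reagents that add atoms: none
Why: Lewis-acid debenzylation of aryl benzyl ethers, in which BCl3 binds the ether oxygen and the benzyl cation is passed to pentamethylbenzene (Friedel–Crafts scavenging) at −78 °C; unlike hydrogenolysis this spares the cinnamate C=C, and it leaves both esters and all three stereocentres alone.

Compound list
1 | 2-bromo-3-hydroxybenzaldehyde | O=Cc1cccc(O)c1Br | starting material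
2 | 3-(benzyloxy)-2-bromobenzaldehyde | O=Cc1cccc(OCc2ccccc2)c1Br | intermediate
3 | 1-(benzyloxy)-2-bromo-3-(2-methoxyethenyl)benzene (E/Z mixture) | COC=Cc1cccc(OCc2ccccc2)c1Br | intermediate
4 | 2-[3-(benzyloxy)-2-bromophenyl]acetaldehyde | O=CCc1cccc(OCc2ccccc2)c1Br | intermediate
5 | 2-[3-(benzyloxy)-2-bromophenyl]acetic acid | OC(=O)Cc1cccc(OCc2ccccc2)c1Br | intermediate
6 | (S)-4-benzyl-1,3-oxazolidin-2-one | O=C1OC[C@H](Cc2ccccc2)N1 | starting material
7 | 2-[3-(benzyloxy)-2-bromophenyl]acetic pivalic anhydride | CC(C)(C)C(=O)OC(=O)Cc1cccc(OCc2ccccc2)c1Br | intermediate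
8 | (S)-4-benzyl-3-{2-[3-(benzyloxy)-2-bromophenyl]acetyl}-1,3-oxazolidin-2-one | O=C1OC[C@H](Cc2ccccc2)N1C(=O)Cc1cccc(OCc2ccccc2)c1Br | intermediate
9 | 3,4-bis(benzyloxy)benzaldehyde | O=Cc1ccc(OCc2ccccc2)c(OCc2ccccc2)c1 | starting material
10 | (Z)-dibutylboron enolate of 8 | CCCCB(CCCC)O/C(=C\c1cccc(OCc2ccccc2)c1Br)N1C(=O)OC[C@@H]1Cc1ccccc1 | intermediate
11 | O-dibutylboryl aldolate of 12 | c1ccc(OCc2ccccc2)c(Br)c1[C@H](C(=O)N1C(=O)OC[C@@H]1Cc1ccccc1)[C@@H](c1ccc(OCc2ccccc2)c(OCc2ccccc2)c1)OB(CCCC)CCCC | intermediate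
12 | (S)-4-benzyl-3-{(2S,3S)-2-[3-(benzyloxy)-2-bromophenyl]-3-[3,4-bis(benzyloxy)phenyl]-3-hydroxypropanoyl}-1,3-oxazolidin-2-one | c1ccc(OCc2ccccc2)c(Br)c1[C@H](C(=O)N1C(=O)OC[C@@H]1Cc1ccccc1)[C@@H](c1ccc(OCc2ccccc2)c(OCc2ccccc2)c1)O | intermediate
13 | (1S,2R)-2-[3-(benzyloxy)-2-bromophenyl]-1-[3,4-bis(benzyloxy)phenyl]propane-1,3-diol | c1ccc(OCc2ccccc2)c(Br)c1[C@H](CO)[C@@H](c1ccc(OCc2ccccc2)c(OCc2ccccc2)c1)O | intermediate
14 | (1S,2R)-2-[3-(benzyloxy)-2-bromophenyl]-1-[3,4-bis(benzyloxy)phenyl]-3-(trityloxy)propan-1-ol | c1ccc(OCc2ccccc2)c(Br)c1[C@H](COC(c2ccccc2)(c2ccccc2)c2ccccc2)[C@@H](c1ccc(OCc2ccccc2)c(OCc2ccccc2)c1)O | intermediate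
15 | (2S,3R)-7-(benzyloxy)-2-[3,4-bis(benzyloxy)phenyl]-3-[(trityloxy)methyl]-2,3-dihydro-1-benzofuran | c1ccc(OCc3ccccc3)c2c1[C@H](COC(c3ccccc3)(c3ccccc3)c3ccccc3)[C@@H](c1ccc(OCc3ccccc3)c(OCc3ccccc3)c1)O2 | intermediate
16 | [(2S,3R)-7-(benzyloxy)-2-[3,4-bis(benzyloxy)phenyl]-2,3-dihydro-1-benzofuran-3-yl]methanol | c1ccc(OCc3ccccc3)c2c1[C@H](CO)[C@@H](c1ccc(OCc3ccccc3)c(OCc3ccccc3)c1)O2 | intermediate
17 | (2S,3S)-7-(benzyloxy)-2-[3,4-bis(benzyloxy)phenyl]-2,3-dihydro-1-benzofuran-3-carbaldehyde | c1ccc(OCc3ccccc3)c2c1[C@H](C=O)[C@@H](c1ccc(OCc3ccccc3)c(OCc3ccccc3)c1)O2 | intermediate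
18 | (2S,3S)-7-(benzyloxy)-2-[3,4-bis(benzyloxy)phenyl]-2,3-dihydro-1-benzofuran-3-carboxylic acid | c1ccc(OCc3ccccc3)c2c1[C@H](C(=O)O)[C@@H](c1ccc(OCc3ccccc3)c(OCc3ccccc3)c1)O2 | intermediate
19 | (R)-3-(3,4-dihydroxyphenyl)lactic acid (danshensu) | O=C(O)[C@H](O)Cc1ccc(O)c(O)c1 | starting material
20 | methyl (R)-3-(3,4-dihydroxyphenyl)-2-hydroxypropanoate | COC(=O)[C@H](O)Cc1ccc(O)c(O)c1 | intermediate
21 | methyl (R)-3-[3,4-bis(benzyloxy)phenyl]-2-hydroxypropanoate | COC(=O)[C@H](O)Cc1ccc(OCc2ccccc2)c(OCc2ccccc2)c1 | intermediate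
22 | methyl (R)-2-(acryloyloxy)-3-[3,4-bis(benzyloxy)phenyl]propanoate | COC(=O)[C@H](OC(=O)C=C)Cc1ccc(OCc2ccccc2)c(OCc2ccccc2)c1 | intermediate
23 | pentabenzyl ether of the target (full name in step 14) | COC(=O)[C@@H](Cc1ccc(OCc2ccccc2)c(OCc2ccccc2)c1)OC(=O)/C=C/c1ccc(OCc2ccccc2)c2c1[C@H](C(=O)O)[C@@H](c1ccc(OCc3ccccc3)c(OCc3ccccc3)c1)O2 | intermediate
24 | CNP0120702.1 (full name in step 15) | COC(=O)[C@@H](Cc1ccc(O)c(O)c1)OC(=O)/C=C/c1ccc(O)c2c1[C@H](C(=O)O)[C@@H](c1ccc(O)c(O)c1)O2 | target

Total step count: 15. Longest linear sequence: 12 (steps 1–10, 14, 15).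

Steps most likely to fail

Step 8. Oxidative addition at a C–Br bond flanked on both sides may be slow. That would leave time for protodebromination or for dehydrogenation of the benzylic alcohol.
- The fallback reverses the polarity of the closure and sets out from 14.
- Bromine–lithium exchange (n-BuLi, 2.2 equiv, THF, −78 °C, the first equivalent taking the hydroxyl proton), B(OMe)3 and aqueous work-up would give the arylboronic acid F1.
- H2O2/NaOH at 0 °C would oxidise this to the phenol F2.
- Catalytic TsOH in CH2Cl2–MeOH would then strip the trityl group and ionise the para-benzyloxy-stabilised benzylic alcohol.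
- The phenol captures the cation on the face away from the C3 hydroxymethyl group. This is the classical acid closure of phenylcoumarans, reversible and trans-selective, with the untouched C3 as the controlling centre.
- The route is rejoined at 16.

Step 15. The ring C2–O1 bond is itself a benzylic aryl ether. BCl3 may ionise it, and the scavenger may capture the cation irreversibly. Cleavage of five ethers may also stall part-way.
- The fallback changes the protecting-group plan while hydrogenolysis is still allowed. It sets out from 18 and 20.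
- H2 over 10% Pd/C in EtOAc–MeOH would turn 18, which has no alkene, into the trihydroxy acid F3.
- MOMCl/iPr2NEt would give the fully protected MOM ester F4, and LiOH in THF–H2O at 0 °C the tris-MOM acid F5.
- In parallel, 20 with MOMCl/K2CO3 in acetone would give the bis-MOM lactate F6, and acryloyl chloride/Et3N its acrylate F7.
- The conditions of step 14 would join F5 and F7 to the penta-MOM ether F8.
- Aqueous TFA in CH2Cl2 at 0 °C to rt would hydrolyse the acetals. No carbon nucleophile is present, so any reversible opening of the ring can only reclose to the trans isomer.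
- The route is rejoined at 24.

Step 14. The catalyst may decay before conversion is complete, or the valuable lactate acrylate may degrade or racemise slowly during long heating with base.
- The fallback separates C–C bond formation from attachment of the lactate. It sets out from 18 and 21.
- Olefination of 18 with an excess of cheap tert-butyl acrylate under the same Pd(OAc)2 system would give the tert-butyl cinnamate acid F9.
- BnBr/K2CO3 in DMF would mask the C3 acid as the benzyl ester F10, and TFA in CH2Cl2 would free the cinnamic acid F11.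
- Steglich esterification (EDC·HCl, DMAP, CH2Cl2) with alcohol 21 would give the hexabenzyl compound F12.
- The BCl3/pentamethylbenzene conditions of step 15 would remove the five ethers and the benzyl ester together.
- The route is rejoined at 24.

Further compounds
F1 | step 8 | [2-(benzyloxy)-6-{(1S,2R)-1-[3,4-bis(benzyloxy)phenyl]-1-hydroxy-3-(trityloxy)propan-2-yl}phenyl]boronic acid | c1ccc(OCc2ccccc2)c(B(O)O)c1[C@H](COC(c2ccccc2)(c2ccccc2)c2ccccc2)[C@@H](c1ccc(OCc2ccccc2)c(OCc2ccccc2)c1)O
F2 | step 8 | 2-(benzyloxy)-6-{(1S,2R)-1-[3,4-bis(benzyloxy)phenyl]-1-hydroxy-3-(trityloxy)propan-2-yl}phenol | c1ccc(OCc2ccccc2)c(O)c1[C@H](COC(c2ccccc2)(c2ccccc2)c2ccccc2)[C@@H](c1ccc(OCc2ccccc2)c(OCc2ccccc2)c1)O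
F3 | step 15 | (2S,3S)-2-(3,4-dihydroxyphenyl)-7-hydroxy-2,3-dihydro-1-benzofuran-3-carboxylic acid | c1ccc(O)c2c1[C@H](C(=O)O)[C@@H](c1ccc(O)c(O)c1)O2
F4 | step 15 | methoxymethyl (2S,3S)-7-(methoxymethoxy)-2-[3,4-bis(methoxymethoxy)phenyl]-2,3-dihydro-1-benzofuran-3-carboxylate | c1ccc(OCOC)c2c1[C@H](C(=O)OCOC)[C@@H](c1ccc(OCOC)c(OCOC)c1)O2
F5 | step 15 | (2S,3S)-7-(methoxymethoxy)-2-[3,4-bis(methoxymethoxy)phenyl]-2,3-dihydro-1-benzofuran-3-carboxylic acid | c1ccc(OCOC)c2c1[C@H](C(=O)O)[C@@H](c1ccc(OCOC)c(OCOC)c1)O2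
F6 | step 15 | methyl (R)-2-hydroxy-3-[3,4-bis(methoxymethoxy)phenyl]propanoate | COC(=O)[C@H](O)Cc1ccc(OCOC)c(OCOC)c1
F7 | step 15 | methyl (R)-2-(acryloyloxy)-3-[3,4-bis(methoxymethoxy)phenyl]propanoate | COC(=O)[C@H](OC(=O)C=C)Cc1ccc(OCOC)c(OCOC)c1
F8 | step 15 | penta(methoxymethyl) ether of 24 | COC(=O)[C@@H](Cc1ccc(OCOC)c(OCOC)c1)OC(=O)/C=C/c1ccc(OCOC)c2c1[C@H](C(=O)O)[C@@H](c1ccc(OCOC)c(OCOC)c1)O2
F9 | step 14 | (2S,3S)-7-(benzyloxy)-2-[3,4-bis(benzyloxy)phenyl]-4-[(E)-3-tert-butoxy-3-oxoprop-1-enyl]-2,3-dihydro-1-benzofuran-3-carboxylic acid | CC(C)(C)OC(=O)/C=C/c1ccc(OCc2ccccc2)c2c1[C@H](C(=O)O)[C@@H](c1ccc(OCc3ccccc3)c(OCc3ccccc3)c1)O2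
F10 | step 14 | benzyl ester of F9 | CC(C)(C)OC(=O)/C=C/c1ccc(OCc2ccccc2)c2c1[C@H](C(=O)OCc1ccccc1)[C@@H](c1ccc(OCc3ccccc3)c(OCc3ccccc3)c1)O2
F11 | step 14 | (E)-3-{(2S,3S)-7-(benzyloxy)-3-[(benzyloxy)carbonyl]-2-[3,4-bis(benzyloxy)phenyl]-2,3-dihydro-1-benzofuran-4-yl}prop-2-enoic acid | OC(=O)/C=C/c1ccc(OCc2ccccc2)c2c1[C@H](C(=O)OCc1ccccc1)[C@@H](c1ccc(OCc3ccccc3)c(OCc3ccccc3)c1)O2
F12 | step 14 | benzyl ester of 23 (hexabenzyl compound) | COC(=O)[C@@H](Cc1ccc(OCc2ccccc2)c(OCc2ccccc2)c1)OC(=O)/C=C/c1ccc(OCc2ccccc2)c2c1[C@H](C(=O)OCc1ccccc1)[C@@H](c1ccc(OCc3ccccc3)c(OCc3ccccc3)c1)O2
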